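Ring B (the cyclohexadienone: C1 carbonyl, C2 butanoyl, C3/C5 enols, C4 quaternary, C6 methylene-bearing) is a cyclised 3,5,7-triketo ester, and C4 is stereogenic only because C3 and C5 lead to different carbons (acylated C2 versus C6). The chirality is therefore stored as ketone versus ester on the quaternary carbon of an acyclic β-keto ester, set by two Fráter–Seebach alkylations of methyl (S)-3-hydroxybutanoate. In the key step the methyl-ketone enolate of this ester is C-acylated by a 3-oxohexanoyl donor (bond C1–C6) and the resulting polyanion closes by Claisen attack on the ester (bond C2–C3). A Mannich/Michael methylene coupling with the aromatic ketone completes the target.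

Key step: step 5

Remark: ring B is drawn, as in the target structure, in one of its rapidly interconverting enol forms; names and descriptors refer to that drawn form.

Step 1
Reactants: 1 methyl (3S)-3-hydroxybutanoate; 2 1-bromo-3-methylbut-2-ene (prenyl bromide)
Product: 3 methyl (2S,3S)-3-hydroxy-2-(3-methylbut-2-en-1-yl)butanoate
Conditions: LiN(i-Pr)2 (2.2 equiv), THF, –78 → –20 °C; then 2, DMPU, –78 → 0 °C; 1 M HCl
Reagents that add atoms: none
Why: Fráter–Seebach alkylation: the dilithium alkoxide-enolate of 1 is a rigid six-membered chelate, and the allylic bromide should add to the enolate face opposite the C3 methyl group, which sets C2 as S (2,3-anti).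

Step 2
Reactants: 3 methyl (2S,3S)-3-hydroxy-2-(3-methylbut-2-en-1-yl)butanoate
Product: 4 methyl (2R,3S)-3-hydroxy-2-methyl-2-(3-methylbut-2-en-1-yl)butanoate
Conditions: LiN(i-Pr)2 (2.5 equiv), THF, –78 → –20 °C; then MeI, DMPU, –78 → 0 °C; 1 M HCl
Reagents that add atoms: iodomethane CI
Why: Second Fráter–Seebach alkylation: the fully substituted chelated enolate of 3 should again be attacked anti to the C3 methyl group, so the incoming methyl takes the place that prenyl took in step 1 and the quaternary carbon is set as 2R under control of the (3S)-carbinol, any minor C2 epimer being removable by chromatography at this stage.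

Step 3
Reactants: 4 methyl (2R,3S)-3-hydroxy-2-methyl-2-(3-methylbut-2-en-1-yl)butanoate
Product: 5 methyl (2R)-2-acetyl-2,5-dimethylhex-4-enoate
Conditions: Dess–Martin periodinane, CH2Cl2, 0 °C → rt
Reagents that add atoms: none
Why: Dess–Martin oxidation of the secondary alcohol under neutral conditions removes the controlling carbinol centre and leaves a non-enolisable quaternary β-keto ester that cannot epimerise and is not exposed to retro-Claisen cleavage.

Step 4
Reactants: 6 phenyl acetate; 7 butanoyl chloride
Product: 8 phenyl 3-oxohexanoate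
Conditions: 6 (2.0 equiv), LiN(i-Pr)2 (2.0 equiv), THF, –78 °C; then 7 (1.0 equiv), –78 °C; AcOH, –78 °C
Reagents that add atoms: none
Why: Crossed Claisen acylation of an ester enolate by an acid chloride: the lithium enolate of 6, kept at –78 °C where it does not lose phenoxide, should be C-acylated by 7, the second equivalent of enolate deprotonates the more acidic β-keto ester as it forms and so protects it from a second acylation, and the cold acetic acid quench returns 8 before any elimination to a ketene can set in.

Step 5
Reactants: 5 methyl (2R)-2-acetyl-2,5-dimethylhex-4-enoate; 8 phenyl 3-oxohexanoate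
Product: 11 (4R)-2-butanoyl-3,5-dihydroxy-4-methyl-4-(3-methylbut-2-en-1-yl)cyclohexa-2,5-dien-1-one, via butanoylketene 9 (not isolated), via triketo ester 10 (not isolated)
Conditions: LiN(SiMe3)2 (2.2 equiv), THF, –78 °C; then lithium enolate of 8 (1.5 equiv; from 8 and LiN(SiMe3)2, THF, –78 °C), –78 °C → rt, then 40 °C; 1 M HCl
Reagents that add atoms: none
Why: The lithium enolate of 5 (the acetyl CH3 is its only enolisable position) should be C-acylated by butanoylketene 9, which the enolate of aryl ester 8 releases by E1cB loss of phenoxide on warming; this crossed Claisen acylation makes the ring C1–C6 bond and gives triketo ester 10 as its polyanion. In 10 the carbanion between the two distal ketones then attacks the methyl ester on the quaternary carbon and expels methoxide, a Dieckmann-type Claisen cyclisation (ring C2–C3 bond) of the kind known for 3,5,7-triketo esters on the way to acylphloroglucinols. This closure is 6-exo-trig at the ester carbonyl and is helped by the gem-dialkyl effect of the quaternary carbon. No new stereocentre is made: the quaternary carbon of 5 is untouched and becomes C4, fixed as R because the former ester carbon becomes C3 (next to acylated C2) and the former ketone carbon becomes C5 (next to free C6). The step needs C- over O-acylation in both bond formations (usual for lithium enolates with ketenes, and in the ring closure the carbocycle is the thermodynamic sink as its triacylmethanide salt, an enol lactone being reopened by lithium methoxide). It also needs Claisen over aldol closure and no retro-Claisen at the quaternary carbon, which the limited excess of a non-nucleophilic amide base and the absence of free alkoxide before ring closure should secure.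

Step 6
Reactants: 12 5-methoxybenzene-1,3-diol (5-methoxyresorcinol); 13 hexanenitrile
Product: 15 1-(2,4-dihydroxy-6-methoxyphenyl)hexan-1-one, via ketiminium chloride 14 (not isolated)
Conditions: ZnCl2, HCl (g), Et2O, 0 °C; then H2O, 100 °C
Reagents that add atoms: water O
Why: Hoesch acylation: the HCl-activated nitrile should attack the electron-rich ring para to a free hydroxyl and ortho to the methoxy group (two equivalent sites), and hydrolysis of ketiminium salt 14 gives the ketone, any 2,6-dihydroxy-4-methoxy isomer from attack between the hydroxyls being doubly chelated, less polar and separable.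

Step 7
Reactants: 11 (4R)-2-butanoyl-3,5-dihydroxy-4-methyl-4-(3-methylbut-2-en-1-yl)cyclohexa-2,5-dien-1-one; 15 1-(2,4-dihydroxy-6-methoxyphenyl)hexan-1-one
Product: 18 (4R)-2-butanoyl-6-[(3-hexanoyl-2,6-dihydroxy-4-methoxyphenyl)methyl]-3,5-dihydroxy-4-methyl-4-(3-methylbut-2-en-1-yl)cyclohexa-2,5-dien-1-one (CNP0219201.1), via Mannich base 16 (not isolated), via exocyclic enone 17 (not isolated)
Conditions: N,N-dimethylmethyleneiminium iodide (1.05 equiv), MeCN, 0 °C → rt; then 15 (1.5 equiv), 60 °C
Reagents that add atoms: N,N-dimethylmethyleneiminium iodide (Eschenmoser's salt) C=[N+](C)C.[I-]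
Why: Mannich reaction at the only free ring carbon of 11 (C6) gives 16, thermal loss of dimethylamine gives exocyclic enone 17, and Michael (Friedel–Crafts-type) addition of phenol 15 through its carbon flanked by the two free hydroxyls, the most nucleophilic ring position, forms the methylene bridge without touching the quaternary stereocentre.

Compound list
1 | methyl (3S)-3-hydroxybutanoate | C[C@H](O)CC(=O)OC | starting material
2 | 1-bromo-3-methylbut-2-ene (prenyl bromide) | CC(C)=CCBr | starting material
3 | methyl (2S,3S)-3-hydroxy-2-(3-methylbut-2-en-1-yl)butanoate | C[C@H](O)[C@H](CC=C(C)C)C(=O)OC | intermediate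
4 | methyl (2R,3S)-3-hydroxy-2-methyl-2-(3-methylbut-2-en-1-yl)butanoate | C[C@H](O)[C@@](C)(CC=C(C)C)C(=O)OC | intermediate
5 | methyl (2R)-2-acetyl-2,5-dimethylhex-4-enoate | CC(=O)[C@@](C)(CC=C(C)C)C(=O)OC | intermediate
6 | phenyl acetate | CC(=O)Oc1ccccc1 | starting material
7 | butanoyl chloride | CCCC(=O)Cl | starting material
8 | phenyl 3-oxohexanoate | CCCC(=O)CC(=O)Oc1ccccc1 | intermediate
9 | butanoylketene (3-oxohex-1-en-1-one) | CCCC(=O)C=C=O | intermediate
10 | methyl (2R)-2-methyl-2-(3-methylbut-2-en-1-yl)-3,5,7-trioxodecanoate | CCCC(=O)CC(=O)CC(=O)[C@@](C)(CC=C(C)C)C(=O)OC | intermediate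
11 | (4R)-2-butanoyl-3,5-dihydroxy-4-methyl-4-(3-methylbut-2-en-1-yl)cyclohexa-2,5-dien-1-one | O=C1C=C(O)[C@@](C)(CC=C(C)C)C(O)=C1C(=O)CCC | intermediate
12 | 5-methoxybenzene-1,3-diol (5-methoxyresorcinol) | COc1cc(O)cc(O)c1 | starting material
13 | hexanenitrile | CCCCCC#N | starting material
14 | 1-(2,4-dihydroxy-6-methoxyphenyl)hexan-1-iminium chloride | CCCCCC(=[NH2+])c1c(OC)cc(O)cc1O.[Cl-] | intermediate
15 | 1-(2,4-dihydroxy-6-methoxyphenyl)hexan-1-one | CCCCCC(=O)c1c(OC)cc(O)cc1O | intermediate
16 | (4R)-2-butanoyl-6-[(dimethylammonio)methyl]-3,5-dihydroxy-4-methyl-4-(3-methylbut-2-en-1-yl)cyclohexa-2,5-dien-1-one iodide | C[NH+](C)CC1=C(O)[C@@](C)(CC=C(C)C)C(O)=C(C(=O)CCC)C1=O.[I-] | intermediate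
17 | (6S)-4-butanoyl-5-hydroxy-6-methyl-2-methylidene-6-(3-methylbut-2-en-1-yl)cyclohex-4-ene-1,3-dione | C=C1C(=O)[C@@](C)(CC=C(C)C)C(O)=C(C(=O)CCC)C1=O | intermediate
18 | (4R)-2-butanoyl-6-[(3-hexanoyl-2,6-dihydroxy-4-methoxyphenyl)methyl]-3,5-dihydroxy-4-methyl-4-(3-methylbut-2-en-1-yl)cyclohexa-2,5-dien-1-one (CNP0219201.1) | CCCCCC(=O)c1c(OC)cc(O)c(CC2=C(O)[C@@](C)(CC=C(C)C)C(O)=C(C(=O)CCC)C2=O)c1O | target

Total step count: 7. Longest linear sequence: 5 steps (steps 1, 2, 3, 5 and 7).

Steps most likely to fail

Step 5. What may go wrong: O-acylation of the enolate of 5 by the ketene, consumption of the ketene by its own precursor enolate (dimerisation) or by the amide base, sluggish loss of phenoxide from the stabilised enolate of 8, incomplete Claisen closure at the hindered ester, or methoxide-induced retro-Claisen cleavage at the quaternary carbon. Fallback, setting out from 5 and 7 and returning at 11, with the ketene generated under neutral conditions: 5 would be silylated (t-BuMe2SiOTf, Et3N, CH2Cl2) to methyl (2R)-2-{1-[(tert-butyldimethylsilyl)oxy]ethenyl}-2,5-dimethylhex-4-enoate F1. Separately, 7 would acylate 2,2-dimethyl-1,3-dioxane-4,6-dione (pyridine, CH2Cl2, 0 °C → rt) to give 5-(1-hydroxybutylidene)-2,2-dimethyl-1,3-dioxane-4,6-dione F2, which on heating with acetone in toluene should give 2,2-dimethyl-6-propyl-4H-1,3-dioxin-4-one F3. Heating F1 with F3 in toluene at 110 °C releases ketene 9 without base, and its hetero-Diels–Alder addition to the silyl enol ether (C–C bond at the ketene carbon) should give methyl (2R)-2-{2-[(tert-butyldimethylsilyl)oxy]-4-oxo-6-propyl-3,4-dihydro-2H-pyran-2-yl}-2,5-dimethylhex-4-enoate F4. Bu4NF followed by DBU in THF in the same flask would open the silyl ketal to 10 and close it to 11 by the same Claisen cyclisation.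

Step 7. What may go wrong: attack of enone 17 at the other free aromatic carbon (between hydroxyl and methoxy), a second alkylation of the product, or self-coupling of 11 if Mannich formation is incomplete. Fallback, setting out from 15 and returning at 18, with the roles of the partners reversed: 15 would first be aminomethylated with the same iminium salt to 1-{3-[(dimethylamino)methyl]-2,4-dihydroxy-6-methoxyphenyl}hexan-1-one F5, which is purified as a single regioisomer and its substitution pattern secured before the chiral partner is committed. Heating F5 with 11 in dioxane at 90 °C would release the ortho-quinone methide 4-hexanoyl-3-hydroxy-5-methoxy-2-methylidenecyclohexa-3,5-dien-1-one F6, to which the C6 carbon of 11 adds to give 18.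

Step 6. What may go wrong: competing acylation at the carbon between the two hydroxyls, giving a hard-to-separate isomer mixture, or double acylation. Fallback, setting out from 13 and returning at 15, with the oxygen pattern set by protection instead of by ring selectivity: Hoesch reaction of 13 with symmetrical phloroglucinol would give 1-(2,4,6-trihydroxyphenyl)hexan-1-iminium chloride F7 and, after hydrolysis, 1-(2,4,6-trihydroxyphenyl)hexan-1-one F8. Chloromethyl methyl ether and i-Pr2NEt would protect the para and one ortho hydroxyl to give 1-[2-hydroxy-4,6-bis(methoxymethoxy)phenyl]hexan-1-one F9. MeI and K2CO3 in acetone would methylate the remaining chelated hydroxyl to give 1-[2-methoxy-4,6-bis(methoxymethoxy)phenyl]hexan-1-one F10, and HCl in methanol would remove both acetals to give 15.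

Further compounds
F1 | step 5 | methyl (2R)-2-{1-[(tert-butyldimethylsilyl)oxy]ethenyl}-2,5-dimethylhex-4-enoate | C=C(O[Si](C)(C)C(C)(C)C)[C@@](C)(CC=C(C)C)C(=O)OC
F2 | step 5 | 5-(1-hydroxybutylidene)-2,2-dimethyl-1,3-dioxane-4,6-dione | CCCC(O)=C1C(=O)OC(C)(C)OC1=O
F3 | step 5 | 2,2-dimethyl-6-propyl-4H-1,3-dioxin-4-one | CCCC1=CC(=O)OC(C)(C)O1
F4 | step 5 | methyl (2R)-2-{2-[(tert-butyldimethylsilyl)oxy]-4-oxo-6-propyl-3,4-dihydro-2H-pyran-2-yl}-2,5-dimethylhex-4-enoate (both epimers at the silyl ketal carbon) | CCCC1=CC(=O)CC(O[Si](C)(C)C(C)(C)C)(O1)[C@@](C)(CC=C(C)C)C(=O)OC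
F5 | step 7 | 1-{3-[(dimethylamino)methyl]-2,4-dihydroxy-6-methoxyphenyl}hexan-1-one | CCCCCC(=O)c1c(OC)cc(O)c(CN(C)C)c1O
F6 | step 7 | 4-hexanoyl-3-hydroxy-5-methoxy-2-methylidenecyclohexa-3,5-dien-1-one | CCCCCC(=O)C1=C(O)C(=C)C(=O)C=C1OC
F7 | step 6 | 1-(2,4,6-trihydroxyphenyl)hexan-1-iminium chloride | CCCCCC(=[NH2+])c1c(O)cc(O)cc1O.[Cl-]
F8 | step 6 | 1-(2,4,6-trihydroxyphenyl)hexan-1-one | CCCCCC(=O)c1c(O)cc(O)cc1O
F9 | step 6 | 1-[2-hydroxy-4,6-bis(methoxymethoxy)phenyl]hexan-1-one | CCCCCC(=O)c1c(O)cc(OCOC)cc1OCOC
F10 | step 6 | 1-[2-methoxy-4,6-bis(methoxymethoxy)phenyl]hexan-1-one | CCCCCC(=O)c1c(OC)cc(OCOC)cc1OCOC
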